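C1–C7 is cut back to a vinyl bromide plus a hydroxymethyl-tin reagent, and C6–O6 to an allylic bromide next to the C5 benzoate. C1 is then removed by cutting C1–C2 and C1–C6 and rejoining C2–C6, and the resulting cyclopentene is cut at C2=C6 to a 1,6-diene.
Ring numbering: C1 is the alkene carbon bearing C7H2OBz, C2 the alkene CH, C3 and C4 the free carbinols, C5 the benzoate carbon, and C6 the carbinol next to C1. C1 is the only ring atom with neither H nor O and lies between C2 and C6, so it can enter as a carbene carbon across the C2=C6 double bond of a five-membered ring that already holds C3, C4 and C5.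
Forward order: a mannoside ring is opened to a chain, the chain is made a diene, and metathesis closes the five-membered carbocycle. CBr2 then adds a three-membered ring whose opening enlarges five to six; O6, C7 and the second benzoate follow.
Stereochemistry: C5, C4 and C3 are C2, C3 and C4 of D-mannose (chiral pool). The benzoate is steered to O5 by the axial-ester rule of orthoester hydrolysis, and C6 is set by oxygen delivery from the C5 benzoate on its own face.

Key step: step 7

Numbering note: all carbocycles carry the target ring numbers defined above. "Upper face" is the face of O3; "lower face" is that of O4, O5 and O6.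
Assumption: the ring enlargement is drawn for the allylic bromide isomer expected to dominate. Minor positional or facial isomers would be carried along, because the solvolysis that follows converges.

Step 1
Reactants: 1 methyl α-D-mannopyranoside
Product: 2 methyl 6-deoxy-6-iodo-α-D-mannopyranoside
Conditions: I2, PPh3, imidazole, THF, reflux
Reagents that add atoms: iodine, [I][I]
Why: Garegg–Samuelsson iodination (Appel-type activation by the iodophosphonium salt followed by SN2 displacement) is selective for the unhindered primary C6 hydroxyl of an unprotected pyranoside and touches no stereocentre.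

Step 2
Reactants: 2 methyl 6-deoxy-6-iodo-α-D-mannopyranoside; 3 trimethyl orthobenzoate
Product: 5 methyl 2-O-benzoyl-6-deoxy-6-iodo-α-D-mannopyranoside, via orthobenzoate 4 (not isolated)
Conditions: PhC(OMe)3, camphorsulfonic acid (catalytic), MeCN, rt; then 80% aq AcOH, 0 °C to rt
Reagents that add atoms: trimethyl orthobenzoate, COC(OC)(OC)c1ccccc1; water, O
Why: Acid-catalysed orthoester exchange engages the cis-2,3-diol in a five-membered ring, and kinetic hydrolysis of such a pyranoside orthoester follows the axial-ester rule, so the benzoate is left on axial O2 (the future O5) while equatorial O3 is freed.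

Step 3
Reactants: 5 methyl 2-O-benzoyl-6-deoxy-6-iodo-α-D-mannopyranoside
Product: 6 methyl 2-O-benzoyl-3,4-bis-O-(tert-butyldimethylsilyl)-6-deoxy-6-iodo-α-D-mannopyranoside
Conditions: TBSOTf, 2,6-lutidine, CH2Cl2, 0 °C to rt
Reagents that add atoms: tert-butyldimethylsilyl triflate, CC(C)(C)[Si](C)(C)OS(=O)(=O)C(F)(F)F
Why: Silyl triflate silylation with a hindered pyridine base is fast and essentially non-basic, so both equatorial hydroxyls, including the crowded second one, should be capped before the axial benzoate can shift to O3.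

Step 4
Reactants: 6 methyl 2-O-benzoyl-3,4-bis-O-(tert-butyldimethylsilyl)-6-deoxy-6-iodo-α-D-mannopyranoside
Product: 7 2-O-benzoyl-3,4-bis-O-(tert-butyldimethylsilyl)-5,6-dideoxy-D-lyxo-hex-5-enose (open-chain aldehyde)
Conditions: Zn dust (activated), THF/H2O, ultrasound, 40 °C
Reagents that add atoms: none
Why: Bernet–Vasella reductive fragmentation: zinc inserts into the C6–I bond and the organozinc expels the ring oxygen, which creates the C5=C6 alkene and unmasks C1 as the aldehyde with loss of methoxide, under near-neutral conditions that leave the ester, the silyl ethers and C2–C4 unchanged.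

Step 5
Reactants: 7 2-O-benzoyl-3,4-bis-O-(tert-butyldimethylsilyl)-5,6-dideoxy-D-lyxo-hex-5-enose
Product: 8 (3R,4R,5R)-4,5-bis(tert-butyldimethylsilyloxy)hepta-1,6-dien-3-yl benzoate
Conditions: CH2I2, Zn, Ti(Oi-Pr)4, THF, rt
Reagents that add atoms: diiodomethane, ICI
Why: Takai methylenation with the gem-dizinc reagent formed in the flask is non-basic and selective for aldehydes over esters, so the α-benzoyloxy aldehyde should be converted into the terminal alkene without epimerisation, β-elimination or attack on the benzoate.

Step 6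
Reactants: 8 (3R,4R,5R)-4,5-bis(tert-butyldimethylsilyloxy)hepta-1,6-dien-3-yl benzoate
Product: 9 (1R,4R,5R)-4,5-bis(tert-butyldimethylsilyloxy)cyclopent-2-en-1-yl benzoate
Conditions: second-generation Grubbs catalyst RuCl2(=CHPh)(PCy3)(H2IMes) (catalytic), CH2Cl2, reflux
Reagents that add atoms: none
Why: Ring-closing olefin metathesis of a 1,6-diene with two monosubstituted alkenes closes the five-membered carbocycle and forms the C2=C6 double bond, driven by loss of ethene, with the three carbinol stereocentres as spectators.

Step 7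
Reactants: 9 (1R,4R,5R)-4,5-bis(tert-butyldimethylsilyloxy)cyclopent-2-en-1-yl benzoate; 10 sodium tribromoacetate
Product: 12 (1S,2R,5R,6R)-2,3-dibromo-5,6-bis(tert-butyldimethylsilyloxy)cyclohex-3-en-1-yl benzoate, via dibromocyclopropane 11 (not isolated)
Conditions: Br3CCO2Na (excess, in portions), n-Bu4NBr (catalytic), dry DME/toluene, 80 °C, then 110 °C
Reagents that add atoms: sodium tribromoacetate, [Na+].[O-]C(=O)C(Br)(Br)Br
Why: Heating 10 expels CO2 to give tribromomethanide, which loses bromide to singlet dibromocarbene, and this adds to the C2=C6 alkene of 9 in a concerted, suprafacial cheletropic [2+1] step that forms C1–C2 and C1–C6 and closes the three-membered ring of 11. At the higher temperature 11 undergoes the two-electron disrotatory electrocyclic opening that is concerted with departure of the endo bromide, so the former C2–C6 bond breaks, the six-membered ring arises by enlargement of the five-membered one rather than by cyclisation, and the 2-bromoallyl cation spanning C2–C1–C6 recombines with bromide. The closest known reaction is dibromocarbene addition to cyclopentene followed by thermal isomerisation of 6,6-dibromobicyclo[3.1.0]hexane to 2,3-dibromocyclohexene. The one new stereocentre, C6, is controlled by the C5 benzoate and the C3 silyl ether: bromide returns on the upper face, either within the ion pair left by an upper-face cyclopropane or by SN2 opening of a transient benzoxonium ion, and it does so at C6 because C2 is screened on that face by the cis C3 silyl ether. The step needs chemoselective capture of an electrophilic carbene by an alkene that two allylic C–O bonds make rather electron-poor, which is secured by a neutral, base-free carbene source used in excess (the benzoate survives) and by the absence of any other π-nucleophile, O–H bond or activated C–H bond in 9. Facial selectivity of the carbene and the position of the allylic bromide need not be perfect, since every isomer ionises to the same allyl cation in step 8.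

Step 8
Reactants: 12 (1S,2R,5R,6R)-2,3-dibromo-5,6-bis(tert-butyldimethylsilyloxy)cyclohex-3-en-1-yl benzoate
Product: 15 (1R,2S,5R,6R)-3-bromo-2-hydroxy-5,6-bis(tert-butyldimethylsilyloxy)cyclohex-3-en-1-yl benzoate, via benzoxonium ion 13 (not isolated), via hemiorthoester 14 (not isolated)
Conditions: AgBF4, CaCO3, acetone/H2O, 0 °C to rt, dark
Reagents that add atoms: water, O
Why: Woodward-type cis-hydroxylation (silver-assisted solvolysis with neighbouring-group participation): silver ion removes the allylic bromide, the carbonyl oxygen of the C5 benzoate closes on C6 of the 2-bromoallyl cation from its own lower face to give cis-fused 13, water adds to the acyl carbon, and 14 collapses by the axial-ester rule in the half-chair that avoids a syn-axial O4/O6 contact (O5 axial, O6 pseudo-equatorial), which sets C6 cis to C5 and should leave the benzoate on O5, while CaCO3 takes up the acid that would endanger the silyl ethers.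

Step 9
Reactants: 15 (1R,2S,5R,6R)-3-bromo-2-hydroxy-5,6-bis(tert-butyldimethylsilyloxy)cyclohex-3-en-1-yl benzoate; 16 (tributylstannyl)methanol
Product: 17 (1R,2R,5R,6R)-2-hydroxy-3-(hydroxymethyl)-5,6-bis(tert-butyldimethylsilyloxy)cyclohex-3-en-1-yl benzoate
Conditions: Bu3SnCH2OH, Pd(PPh3)4 (catalytic), 1,4-dioxane, 100 °C
Reagents that add atoms: (tributylstannyl)methanol, CCCC[Sn](CCCC)(CCCC)CO
Why: Stille coupling: zerovalent palladium adds oxidatively to the C1–Br bond, the hydroxymethyl group is transferred from tin in preference to butyl, and reductive elimination forms C1–C7 under neutral conditions that tolerate the free C6 hydroxyl, the homoallylic benzoate and the silyl ethers.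

Step 10
Reactants: 17 (1R,2R,5R,6R)-2-hydroxy-3-(hydroxymethyl)-5,6-bis(tert-butyldimethylsilyloxy)cyclohex-3-en-1-yl benzoate; 18 benzoyl chloride
Product: 19 [(3R,4R,5R,6R)-5-(benzoyloxy)-3,4-bis(tert-butyldimethylsilyloxy)-6-hydroxycyclohex-1-en-1-yl]methyl benzoate
Conditions: BzCl (1.05 equiv), pyridine, CH2Cl2, −40 °C
Reagents that add atoms: benzoyl chloride, O=C(Cl)c1ccccc1
Why: Kinetically selective acylation: at low temperature with one equivalent of acid chloride the unhindered primary allylic O7 hydroxyl reacts much faster than the secondary O6 hydroxyl wedged between C1 and the C5 benzoate.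

Step 11
Reactants: 19 [(3R,4R,5R,6R)-5-(benzoyloxy)-3,4-bis(tert-butyldimethylsilyloxy)-6-hydroxycyclohex-1-en-1-yl]methyl benzoate
Product: 20 [(3R,4S,5R,6R)-5-(benzoyloxy)-3,4,6-trihydroxycyclohex-1-en-1-yl]methyl benzoate
Conditions: HF·pyridine, THF, 0 °C to rt, polyethylene vessel
Reagents that add atoms: none
Why: Fluoride-induced cleavage of the Si–O bonds in a mildly acidic medium frees O3 and O4 without generating alkoxides, so benzoate migration along the cis O4/O5/O6 array or from O7 to O6 should not set in and no stereocentre is affected.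

Compound list
1 | methyl α-D-mannopyranoside | CO[C@@H]1[C@@H](O)[C@@H](O)[C@H](O)[C@@H](CO)O1 | starting material
2 | methyl 6-deoxy-6-iodo-α-D-mannopyranoside | CO[C@@H]1[C@@H](O)[C@@H](O)[C@H](O)[C@@H](CI)O1 | intermediate
3 | trimethyl orthobenzoate | COC(OC)(OC)c1ccccc1 | starting material
4 | methyl 6-deoxy-6-iodo-2,3-O-(α-methoxybenzylidene)-α-D-mannopyranoside (cyclic 2,3-orthobenzoate, either configuration at the orthoester carbon; formed in the flask) | CO[C@@H]1[C@H]2OC(OC)(c3ccccc3)O[C@H]2[C@H](O)[C@@H](CI)O1 | intermediate
5 | methyl 2-O-benzoyl-6-deoxy-6-iodo-α-D-mannopyranoside | CO[C@@H]1[C@@H](OC(=O)c2ccccc2)[C@@H](O)[C@H](O)[C@@H](CI)O1 | intermediate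
6 | methyl 2-O-benzoyl-3,4-bis-O-(tert-butyldimethylsilyl)-6-deoxy-6-iodo-α-D-mannopyranoside | CO[C@@H]1[C@@H](OC(=O)c2ccccc2)[C@@H](O[Si](C)(C)C(C)(C)C)[C@H](O[Si](C)(C)C(C)(C)C)[C@@H](CI)O1 | intermediate
7 | 2-O-benzoyl-3,4-bis-O-(tert-butyldimethylsilyl)-5,6-dideoxy-D-lyxo-hex-5-enose (aldehyde carbon = future C6) | O=C[C@@H](OC(=O)c1ccccc1)[C@@H](O[Si](C)(C)C(C)(C)C)[C@H](O[Si](C)(C)C(C)(C)C)C=C | intermediate
8 | (3R,4R,5R)-4,5-bis(tert-butyldimethylsilyloxy)hepta-1,6-dien-3-yl benzoate | C=C[C@@H](OC(=O)c1ccccc1)[C@@H](O[Si](C)(C)C(C)(C)C)[C@H](O[Si](C)(C)C(C)(C)C)C=C | intermediate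
9 | (1R,4R,5R)-4,5-bis(tert-butyldimethylsilyloxy)cyclopent-2-en-1-yl benzoate (target numbering: C5 benzoate, C4 and C3 silyl ethers, O3 trans to O4, O4 cis to O5) | C1=C[C@@H](O[Si](C)(C)C(C)(C)C)[C@H](O[Si](C)(C)C(C)(C)C)[C@@H]1OC(=O)c1ccccc1 | intermediate
10 | sodium tribromoacetate | [Na+].[O-]C(=O)C(Br)(Br)Br | starting material
11 | 6,6-dibromo-3,4-bis(tert-butyldimethylsilyloxy)bicyclo[3.1.0]hexan-2-yl benzoate, CBr2 bridge on the upper face, opposite to the benzoate (formed in the flask) | BrC1(Br)[C@H]2[C@@H](O[Si](C)(C)C(C)(C)C)[C@H](O[Si](C)(C)C(C)(C)C)[C@H](OC(=O)c3ccccc3)[C@@H]12 | intermediate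
12 | (1S,2R,5R,6R)-2,3-dibromo-5,6-bis(tert-butyldimethylsilyloxy)cyclohex-3-en-1-yl benzoate (target numbering: 1,6-dibromide, C6–Br trans to the C5 benzoate) | BrC1=C[C@@H](O[Si](C)(C)C(C)(C)C)[C@H](O[Si](C)(C)C(C)(C)C)[C@H](OC(=O)c2ccccc2)[C@H]1Br | intermediate
13 | cis-fused 2-phenyl-1,3-dioxolan-2-ylium (benzoxonium) tetrafluoroborate bridging O5 and O6 on the lower face (formed in the flask) | BrC1=C[C@@H](O[Si](C)(C)C(C)(C)C)[C@H](O[Si](C)(C)C(C)(C)C)[C@@H]2OC(c3ccccc3)=[O+][C@H]12.F[B-](F)(F)F | intermediate
14 | cis-fused 2-hydroxy-2-phenyl-1,3-dioxolane (hemiorthoester) bridging O5 and O6 (formed in the flask) | BrC1=C[C@@H](O[Si](C)(C)C(C)(C)C)[C@H](O[Si](C)(C)C(C)(C)C)[C@@H]2OC(O)(c3ccccc3)O[C@H]12 | intermediate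
15 | (1R,2S,5R,6R)-3-bromo-2-hydroxy-5,6-bis(tert-butyldimethylsilyloxy)cyclohex-3-en-1-yl benzoate (target numbering: C1–Br, O6–H cis to the C5 benzoate) | BrC1=C[C@@H](O[Si](C)(C)C(C)(C)C)[C@H](O[Si](C)(C)C(C)(C)C)[C@H](OC(=O)c2ccccc2)[C@@H]1O | intermediate
16 | (tributylstannyl)methanol | CCCC[Sn](CCCC)(CCCC)CO | starting material
17 | (1R,2R,5R,6R)-2-hydroxy-3-(hydroxymethyl)-5,6-bis(tert-butyldimethylsilyloxy)cyclohex-3-en-1-yl benzoate | OCC1=C[C@@H](O[Si](C)(C)C(C)(C)C)[C@H](O[Si](C)(C)C(C)(C)C)[C@H](OC(=O)c2ccccc2)[C@@H]1O | intermediate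
18 | benzoyl chloride | O=C(Cl)c1ccccc1 | starting material
19 | [(3R,4R,5R,6R)-5-(benzoyloxy)-3,4-bis(tert-butyldimethylsilyloxy)-6-hydroxycyclohex-1-en-1-yl]methyl benzoate | O=C(OCC1=C[C@@H](O[Si](C)(C)C(C)(C)C)[C@H](O[Si](C)(C)C(C)(C)C)[C@H](OC(=O)c2ccccc2)[C@@H]1O)c1ccccc1 | intermediate
20 | [(3R,4S,5R,6R)-5-(benzoyloxy)-3,4,6-trihydroxycyclohex-1-en-1-yl]methyl benzoate (CNP0198957.6) | O=C(OCC1=C[C@@H](O)[C@H](O)[C@H](OC(=O)c2ccccc2)[C@@H]1O)c1ccccc1 | target

Total step count: 11. Longest linear sequence: 11 steps (1 to 20).

Steps most likely to fail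

Step 7. Carbene capture may be slow, because the alkene is inductively deactivated and screened on both faces by allylic C–O substituents, so self-destruction of the carbene can outrun cyclopropanation. At the temperature needed for ring opening, loss of HBr from the allylic bromide may also start an aromatisation. The fallback gives up the ring enlargement and closes the six-membered ring directly.
- It sets out from aldehyde 7, whose carbonyl carbon is already C6.
- Aldehyde 7 is coupled under Nozaki–Hiyama–Kishi conditions (CrCl2, NiCl2 catalytic, DMF, rt) with [(2-bromoprop-2-en-1-yl)oxy](tert-butyl)dimethylsilane F1, made from commercial 2-bromoprop-2-en-1-ol with TBSCl and imidazole.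
- This should give the Felkin–Anh dienol F2, with O6 anti to O5 in the chain and therefore cis in the ring.
- Ring-closing metathesis with the second-generation Grubbs catalyst RuCl2(=CHPh)(PCy3)(H2IMes) in refluxing CH2Cl2 forms C1=C2 and gives the cyclohexene tris(silyl ether) F3.
- Pyridine-buffered HF·pyridine in THF at 0 °C removes only the primary O7 silyl group, and the route is rejoined at 17.

Step 8. The hemiorthoester may collapse toward the wrong oxygen, or the acyl group may shift from O5 to O6 afterwards. Water may also capture the allyl cation at C2 before the benzoate closes. The fallback sets out from 12 and installs O6 at the ketone level, so no dioxolane has to be hydrolysed.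
- Kornblum-type oxidation (AgBF4, DMSO, then Et3N, 0 °C) converts the allylic bromide into the 2-bromocyclohexenone F4, with the benzoate still on O5.
- Luche reduction (NaBH4, CeCl3·7H2O, MeOH, −78 °C) should deliver hydride anti to the C5–O bond (polar Felkin–Anh, axial attack). This places O6 cis to O5 and rejoins the route at 15.

Step 9. Transfer of the hydroxymethyl group from tin to palladium may be sluggish at a vinyl bromide flanked by the C6 carbinol, which would allow butyl transfer, protodebromination and thermal acyl migration to compete. The fallback sets out from 15 and brings in C7 as carbon monoxide.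
- Reductive carbonylation (CO, Pd(PPh3)4 catalytic, Bu3SnH added slowly, toluene, 60 °C) gives the cyclohexenecarbaldehyde F5.
- Luche reduction (NaBH4, CeCl3·7H2O, MeOH, −78 °C), which spares the benzoate, gives the primary allylic alcohol and rejoins the route at 17.

Further compounds
F1 | step 7 | [(2-bromoprop-2-en-1-yl)oxy](tert-butyl)dimethylsilane | C=C(Br)CO[Si](C)(C)C(C)(C)C
F2 | step 7 | 5,6-bis(tert-butyldimethylsilyloxy)-2-[(tert-butyldimethylsilyloxy)methyl]-3-hydroxyocta-1,7-dien-4-yl benzoate (open-chain C7–C1–C6–C5–C4–C3–C2 array, O6/O5 and O5/O4 erythro, O4/O3 threo) | C=C(CO[Si](C)(C)C(C)(C)C)[C@@H](O)[C@@H](OC(=O)c1ccccc1)[C@@H](O[Si](C)(C)C(C)(C)C)[C@H](O[Si](C)(C)C(C)(C)C)C=C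
F3 | step 7 | 3,4-bis(tert-butyldimethylsilyloxy)-1-[(tert-butyldimethylsilyloxy)methyl]-6-hydroxycyclohex-1-en-5-yl benzoate (target numbering) | CC(C)(C)[Si](C)(C)OCC1=C[C@@H](O[Si](C)(C)C(C)(C)C)[C@H](O[Si](C)(C)C(C)(C)C)[C@H](OC(=O)c2ccccc2)[C@@H]1O
F4 | step 8 | 1-bromo-3,4-bis(tert-butyldimethylsilyloxy)-6-oxocyclohex-1-en-5-yl benzoate (target numbering) | BrC1=C[C@@H](O[Si](C)(C)C(C)(C)C)[C@H](O[Si](C)(C)C(C)(C)C)[C@H](OC(=O)c2ccccc2)C1=O
F5 | step 9 | 1-formyl-3,4-bis(tert-butyldimethylsilyloxy)-6-hydroxycyclohex-1-en-5-yl benzoate (target numbering) | O=CC1=C[C@@H](O[Si](C)(C)C(C)(C)C)[C@H](O[Si](C)(C)C(C)(C)C)[C@H](OC(=O)c2ccccc2)[C@@H]1O
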